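The readings are simulated from invented constants, noise included.

Charging the second end groups at 0.950 equiv of the first end groups, short of equal amounts, is a decision about how far this flask can go.

| setting | green | flask |
|---|---|---|
| first end groups | 1.5 M | 1.5 M |
| second end groups | 0.95 equiv | 0.950 equiv |
| remark | the very flask that is asked about, followed so far |  |
| time |  | 25 h |

green run (percent of the first end groups charged): time / h: links / % = 0.833: 80.4; 1.33: 85.7; 2.00: 88.1; 4.00: 92.3; 6.00: 93.9; 10.0: 94.7

(scatter of a reading: 1 percentage point)

* at 25 h, what has stopped the reaction, if anything has (the second end groups has run out first / all of the first end groups has reacted / forward and back rates have come level / it is still moving)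
* how much links there is at 25 h, in percent of the first end groups charged

- the reaction counts as stopped when no species that holds the first end groups changes by six tenths of a point or more over the second half of the time

Counting one first end group and one second end group per link, links have a ceiling. Call it C = 95.0%, the charged equivalents of second end groups written as a percentage of the first end groups charged: the limiting-reagent ceiling on links. The green run, this same flask followed so far, stands at 94.7% at 10.0 h. That is 0.3 percentage points below C, less than the scatter of 1 point. At 6.00 h the gap was 1.1 points, so the readings have moved towards C, though by 0.8 points, less than the scatter, and 15.0 h more remain. The reckoning here therefore commits to links at C by 25 h, with the second end groups as the charge that ends the reaction.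

The forecast gives the second end groups has run out first and 94.9%, which lies 0.1 points under C. Its ground is a second-order constant of about 0.27 per hour, “constant within the scatter”.

The flask gives the second end groups has run out first and 95.0%.

    first end groups ⇌ dormant form (K = 0.650, k = 2.55 × 10⁻⁴ /s)
    first end groups + second end groups → links + released group (k = 0.00165 /M/s)

At 25.0 h this flask holds links at 95.0% against C of 95.0%, with 0.0065% of the second end groups' own charge left. The neighbour charged with 0.380 equiv of second end groups has C = 38.0% and ends at 38.0% links. At 0.117 h this flask's first end groups pass into links 4.6 times as fast as into the dormant form, counting that reversible step's forward rate alone. Its backward turnover comes to 98% of the forward one, and at 25.0 h the dormant form holds 1.97% of the first end groups charged.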